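The data were generated by integration with constants of no real substance; noise was put on by code.

If incoming ligand is the limiting reagent, the part of a flask's starting complex that can react is its ligand charge per complex charge, divided by what each reacted complex costs.

| flask | starting complex | incoming ligand | scavenger | remark | time |
|---|---|---|---|---|---|
| Thursday's | 0.75 M | 0.25 M | 0.75 M | run made earlier |  |
| flask | 0.50 M | 0.250 M | 0.750 M |  | 8.0 d |

Thursday's run (percent of the starting complex charged)

| time / h | starting complex / % | complex with two exchanged / % |
|---|---|---|
| 6.00 | 89 | 5 |
| 12.0 | 85 | 7 |
| 15.0 | 83 | 6 |
| 20.0 | 83 | 9 |
| 30.0 | 77 | 6 |
| 40.0 | 75 | 5 |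

(scatter of a reading: 1.5 percentage points)

- the earlier runs do not show how much of incoming ligand is bound; that part of a forecast is a guess

* part of the starting complex that has reacted at 8.0 d
* share of the unused incoming ligand that is free and not bound as idle adduct, at 8.0 d

This flask held 50.0% ligand per complex charged. I priced that in two ways. At 40.0 h, Thursday's run had lost 25.0% of its starting complex and showed 5% as complex with two exchanged. Counting one ligand per reacted complex and one more for each of those gave 1.20: the ligand bill, incoming ligand taken per starting complex reacted. It predicted 41.7% for this flask.

The second way took Thursday's run as finished. Its 33.3% ligand per complex over the same loss made a bill of 1.33, hence 37.5%. The two parted, and the second cheated: Thursday's starting complex still fell 8 percentage points after 20.0 h, against a scatter of 1.5 points, so that run was not finished. The first counted nothing unseen and could run low, so I expected a value between them. This flask's 8.0 d was 4.80 times Thursday's span, so I reckoned with incoming ligand as its limiting reagent. The readings said nothing of the idle adduct.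

The forecast gave 40% reacted and 60% free, holding that “the new flask should therefore also be ligand-limited”.

The flask gave 39.5% reacted, within the forecast's margin, and 100% free, 40 points above the forecast. Its bill was 1.27, between my two. The idle adduct made no difference to the reacted part.

    complex with two exchanged + incoming ligand → leaving ligand + complex with three exchanged (k = 0.193 /M/h)
    scavenger + leaving ligand → scavenged by-product (k = 3.65 /M/h)
    starting complex + incoming ligand → leaving ligand + complex with one exchanged (k = 0.104 /M/h)
    complex with three exchanged + incoming ligand → leaving ligand + complex with four exchanged (k = 0.00337 /M/h)
    leaving ligand + incoming ligand ⇌ idle adduct, settled at all times (K = 11.7 /M)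
    starting complex + complex with two exchanged → side product (k = 0.0270 /M/h)
    complex with one exchanged + incoming ligand → leaving ligand + complex with two exchanged (k = 0.979 /M/h)

This flask had not quite come to rest: with 0% of its incoming ligand left at 8.0 d, its reacted part stood at 39.5%, and at 80.0 d, ten times that time, it stood at 42.8%. Between those two times, complex with two exchanged went from 3.25% to 0%, and side product, counted as two, rose from 24.8% to 31.3%. For the neighbour with 0.20 M of starting complex, my bill of 1.20 gave 104%, more than its charge holds. That neighbour reached 63.0% at 8.0 d, a bill of about 1.99, with 21.6% as complex with three exchanged.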